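**Plan**

1. Numbering: C1 (angelate carbinol), C2 (epoxyangelate carbinol), C3=C4 (Me on C4), C5 and C10 (ring-fusion CH), C6H2, C7=O, C8(Me)=C9, C11 (CMe2). Ring A is the seven-membered ring C1–C5/C10/C11 and ring B the six-membered ring C5–C10.
2. Cuts: first the two ester C–O bonds. Then C8=C9 and C7=O go back to a C7 silyl ether, the C1/C2 diol to an ene-1,2-dione, and the C4 methyl to a C4 ketone. The resulting cis-fused dione 17 is cut at C5–C10 and C1–C11 while C1–C5 is re-joined.
3. Enabling feature: in ring A, C1 and C4 are linked by C2–C3, which gives a cyclopentane-1,3-dione once C1–C5 is drawn. They are also linked by C11–C10–C5, a 1,5-dicarbonyl path whose C10–C11 unit is an isopropylidene alkene held to C5 by the chain C6–C9 that becomes ring B.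
4. Forward order: the chain C6–C11 is built (aldol for C7–C8, copper-catalysed coupling for C9–C10) and joined at C5–C6 by reductive alkylation of cyclopentane-1,3-dione. One photochemical step closes ring B and a cyclobutane and opens them to ring A. Ring A is then methylated and oxidised, the esters go on, and the ring B enone comes last.
5. Stereochemistry: the (S)-oxazolidinone sets C7 and C8. These set C10 (chair-like photocyclisation), C10 sets C5 (kinetic protonation), and C7/C8 are later erased. C2 comes from convex-face hydride attack and C1 from C2-OH-directed hydride delivery. The epoxide comes from Sharpless epoxidation with L-(+)-diethyl tartrate and the Z-alkene from angelic acid.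

Key step: step 10

Remark: α is the face of the bicycle that carries H5 and H10, and β is the face over which ring B is folded. It is assumed that external reagents reach ring A from the α face. Descriptors of bicyclic compounds use the atom numbers of the plan.

Step 1
Reactants: 1 (S)-4-benzyl-3-propionyloxazolidin-2-one; 2 2-(benzyloxy)acetaldehyde
Product: 3 (S)-4-benzyl-3-[(2S,3S)-4-(benzyloxy)-3-hydroxy-2-methylbutanoyl]oxazolidin-2-one
Conditions: Bu2BOTf, Et3N, CH2Cl2, −78 → 0 °C; then H2O2, MeOH, pH 7 buffer, 0 °C
Reagents that add atoms: none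
Why: Evans syn-aldol reaction, in which the Z-boron enolate reacts through a Zimmerman–Traxler chair on the face left open by the benzyl group of the (S)-auxiliary and so forms C7–C8 with C7-OH and C8-Me syn in the absolute sense needed later.

Step 2
Reactants: 3 aldol adduct
Product: 4 (S)-4-benzyl-3-[(2S,3S)-4-(benzyloxy)-3-(tert-butyldimethylsilyloxy)-2-methylbutanoyl]oxazolidin-2-one
Conditions: TBSOTf, 2,6-lutidine, CH2Cl2, 0 °C
Reagents that add atoms: tert-butyldimethylsilyl triflate (TBSOTf), CC(C)(C)[Si](C)(C)OS(=O)(=O)C(F)(F)F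
Why: Silylation of a secondary alcohol with a silyl triflate is routine, blocks retro-aldol cleavage and gives an ether at C7 that should last until step 21.

Step 3
Reactants: 4 silylated imide
Product: 5 (2R,3S)-4-(benzyloxy)-3-(tert-butyldimethylsilyloxy)-2-methylbutan-1-ol
Conditions: LiBH4, MeOH (1 equiv), Et2O, 0 °C
Reagents that add atoms: none
Why: Reductive removal of the Evans auxiliary with LiBH4 gives the primary alcohol at C9 without epimerisation at C8 and returns the oxazolidinone.

Step 4
Reactants: 5 primary alcohol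
Product: 6 [(2S,3S)-1-(benzyloxy)-4-iodo-3-methylbutan-2-yl]oxy(tert-butyl)dimethylsilane
Conditions: I2, PPh3, imidazole, CH2Cl2, 0 °C → rt
Reagents that add atoms: iodine, II
Why: Appel-type iodination of a primary alcohol runs under nearly neutral conditions that spare the benzyl and silyl ethers and touch no stereocentre.

Step 5
Reactants: 6 primary iodide; 7 2-methylprop-1-enylmagnesium bromide (commercial THF solution)
Product: 8 [(2S,3R)-1-(benzyloxy)-3,6-dimethylhept-5-en-2-yl]oxy(tert-butyl)dimethylsilane
Conditions: CuI (10 mol %), THF, −30 → 0 °C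
Reagents that add atoms: none
Why: Copper-catalysed cross-coupling of a primary alkyl iodide with an alkenyl Grignard reagent forms C9–C10 and brings in the isopropylidene unit C10=C11 in one operation.

Step 6
Reactants: 8 benzyl ether
Product: 9 (2S,3R)-2-(tert-butyldimethylsilyloxy)-3,6-dimethylhept-5-en-1-ol
Conditions: lithium 4,4'-di-tert-butylbiphenylide (LiDBB), THF, −78 °C; then H2O, −78 °C → rt
Reagents that add atoms: none
Why: Reductive cleavage of the benzyl ether by an arene radical anion leaves the isolated trisubstituted alkene and the silyl ether untouched, and the cold quench should forestall 1,2-silyl migration.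

Step 7
Reactants: 9 primary alcohol
Product: 10 (2S,3R)-2-(tert-butyldimethylsilyloxy)-3,6-dimethylhept-5-enal
Conditions: Dess–Martin periodinane, CH2Cl2, 0 °C → rt
Reagents that add atoms: none
Why: Dess–Martin oxidation is fast and base-free, so the α-silyloxy aldehyde (C6) should form without epimerisation at C7.

Step 8
Reactants: 10 aldehyde; 11 cyclopentane-1,3-dione
Product: 13 2-[(2R,3R)-2-(tert-butyldimethylsilyloxy)-3,6-dimethylhept-5-enyl]-3-hydroxycyclopent-2-enone, via alkylidene dione 12 (not isolated)
Conditions: Hantzsch ester (diethyl 1,4-dihydro-2,6-dimethylpyridine-3,5-dicarboxylate), L-proline (5 mol %), CH2Cl2, rt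
Reagents that add atoms: none
Why: Organocatalytic three-component reductive alkylation (Knoevenagel condensation, then transfer hydrogenation of the alkylidene dione by the Hantzsch ester) forms C5–C6 with clean C-monoalkylation, which direct alkylation of the dione with an unactivated halide does not give.

Step 9
Reactants: 13 2-alkyl dione (enol form)
Product: 14 benzyl 2-[(2R,3R)-2-(tert-butyldimethylsilyloxy)-3,6-dimethylhept-5-enyl]-3-oxocyclopent-1-enyl carbonate
Conditions: CbzCl, Et3N, CH2Cl2, 0 °C
Reagents that add atoms: benzyl chloroformate (CbzCl), O=C(Cl)OCc1ccccc1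
Why: O-acylation of the fully enolised 2-alkyl-1,3-dione can give only one enol carbonate, because rotation about C5–C6 makes both carbonyl groups equivalent, and it turns the associated enol into a soluble enone chromophore whose oxygen can be freed later under neutral conditions.

Step 10
Reactants: 14 enol benzyl carbonate
Product: 17 cis-fused (5R,7R,8R,10S)-7-(tert-butyldimethylsilyloxy)-8,11,11-trimethylbicyclo[5.4.0]undecane-1,4-dione, via cyclobutyl benzyl carbonate photoadduct 15 (not isolated), via cyclobutanol 16 (not isolated)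
Conditions: hν (medium-pressure Hg lamp, Pyrex, λ > 290 nm), degassed MeCN (5 mM), 10 °C; solvent switch to EtOAc, then H2 (1 atm), 10% Pd/C, rt
Reagents that add atoms: none
Why: Light absorbed by the 3-acyloxy-2-alkylcyclopentenone of 14 gives the triplet enone, in which C5 bonds to C10 (6-exo closure of ring B over the chain C6–C9) to leave a 1,4-biradical with a tertiary centre at C11 and an oxygen-bearing centre at C1, and radical recombination C1–C11 then closes the four-membered ring cis to both neighbours (15). Neutral hydrogenolysis of the benzyl carbonate frees cyclobutanol 16 with loss of toluene and CO2, and its strained C1–C5 bond, β to the C4 ketone, breaks by retro-aldol reaction, so that ring A is not cyclised but arises by merging the five- and four-membered rings (two-carbon ring expansion). The closest known reaction type is the intramolecular de Mayo reaction of enol esters and enol carbonates of 2-alkenyl cyclic 1,3-diones. C10 is controlled by C7 and C8: the tether reacts in the chair that keeps OTBS and methyl equatorial and the alkene pseudo-equatorial, since an axial alkene would push C8 against the Z-methyl on C11 (A(1,3) strain), which places C11 cis to the C8 methyl. C5 is controlled by C10: in the C4=C5 enol the quaternary C11 stands pseudo-axial on ring B and shields the β face, so kinetic ketonisation delivers the proton anti to C11 and cis to H10, and the neutral medium prevents later equilibration. The step needs straight rather than crossed regiochemistry and closure rather than hydrogen transfer, and the substrate secures the first through the six- versus seven-membered first ring closure and the tertiary radical at C11.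

Step 11
Reactants: 17 cis-fused 1,4-dione
Product: 18 (4S,5R,7R,8R,10S)-7-(tert-butyldimethylsilyloxy)-4-hydroxy-4,8,11,11-tetramethylbicyclo[5.4.0]undecan-1-one
Conditions: MeLi, CeCl3 (anhydrous), THF, −78 °C; then H2O
Reagents that add atoms: methyllithium, [Li]C
Why: Organocerium 1,2-addition is almost non-basic, so C5 keeps its configuration, and it selects the C4 ketone because C1 is neopentyl next to C11, with attack from the α face placing the hydroxyl β (a centre that is erased in step 13).

Step 12
Reactants: 18 hydroxy ketone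
Product: 19 (2S,4S,5R,7R,8R,10S)-7-(tert-butyldimethylsilyloxy)-2,4-dihydroxy-4,8,11,11-tetramethylbicyclo[5.4.0]undecan-1-one
Conditions: KN(SiMe3)2 (2.3 equiv), THF, −78 °C; 2-(phenylsulfonyl)-3-phenyloxaziridine; then AcOH
Reagents that add atoms: 2-(phenylsulfonyl)-3-phenyloxaziridine (Davis oxaziridine), O=S(=O)(c1ccccc1)N1OC1c1ccccc1
Why: Davis oxidation of the potassium enolate is regiospecific because C11 is quaternary and C2 is the only enolisable position of the C1 ketone, and the configuration at C2 (α expected) does not matter since it is erased in the next step.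

Step 13
Reactants: 19 dihydroxy ketone
Product: 21 (5R,7R,8R,10S)-7-(tert-butyldimethylsilyloxy)-4,8,11,11-tetramethylbicyclo[5.4.0]undec-3-ene-1,2-dione, via hydroxy 1,2-dione 20 (not isolated)
Conditions: Dess–Martin periodinane, CH2Cl2, rt; then PPTS (10 mol %), rt
Reagents that add atoms: none
Why: Dess–Martin oxidation makes C2 a ketone, after which the tertiary C4 hydroxyl is β to it and leaves in an aldol-type dehydration through the C2 enol, so that only the conjugated C3=C4 alkene can form and neither the C4=C5 nor the exocyclic isomer, while the mild acid should leave C5 alone.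

Step 14
Reactants: 21 ene-1,2-dione
Product: 22 (2R,5R,7R,8R,10S)-7-(tert-butyldimethylsilyloxy)-2-hydroxy-4,8,11,11-tetramethylbicyclo[5.4.0]undec-3-en-1-one
Conditions: NaBH4, CeCl3·7H2O, MeOH, −78 °C
Reagents that add atoms: none
Why: Luche reduction is 1,2-selective and prefers the accessible enone carbonyl C2 to the neopentyl C1, and hydride should arrive from the convex α face because the axial C9–H of ring B lies over the β face, which puts the C2 hydroxyl β (2R).

Step 15
Reactants: 22 α-hydroxy ketone
Product: 23 (1R,2R,5R,7R,8R,10S)-7-(tert-butyldimethylsilyloxy)-4,8,11,11-tetramethylbicyclo[5.4.0]undec-3-ene-1,2-diol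
Conditions: Me4NBH(OAc)3, MeCN/AcOH (1:1), −20 °C → rt
Reagents that add atoms: none
Why: Saksena–Evans hydroxyl-directed reduction, in which the acetoxyborohydride bound to the β C2-OH hands its hydride to the β face of C1, so that the trans-diol with C1-OH α (1R) should result.

Step 16
Reactants: 24 angelic acid, (Z)-2-methylbut-2-enoic acid
Product: 25 (Z)-2-methylbut-2-en-1-ol
Conditions: LiAlH4, Et2O, 0 °C
Reagents that add atoms: none
Why: Hydride reduction of the acid to the allylic alcohol proceeds by 1,2-attack and keeps the Z geometry.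

Step 17
Reactants: 25 (Z)-allylic alcohol
Product: 26 [(2S,3R)-2,3-dimethyloxiran-2-yl]methanol
Conditions: t-BuOOH, Ti(OiPr)4 (10 mol %), L-(+)-diethyl tartrate (12 mol %), 4 Å molecular sieves, CH2Cl2, −20 °C
Reagents that add atoms: tert-butyl hydroperoxide, CC(C)(C)OO
Why: Katsuki–Sharpless asymmetric epoxidation with L-(+)-diethyl tartrate delivers oxygen to the alkene face that gives the (2S,3R) epoxy alcohol, and the syn addition keeps CH2OH and the C3 methyl cis as in the Z-alkene.

Step 18
Reactants: 26 epoxy alcohol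
Product: 27 (2R,3R)-2,3-dimethyloxirane-2-carboxylic acid (epoxyangelic acid)
Conditions: TEMPO (20 mol %), PhI(OAc)2, MeCN/H2O (1:1), rt
Reagents that add atoms: water, O
Why: Oxoammonium-mediated oxidation takes the primary alcohol through the aldehyde hydrate to the acid without opening the epoxide, and the descriptor at C2 changes to R only through the change in priorities.

Step 19
Reactants: 23 trans-diol; 27 epoxyangelic acid
Product: 28 C2 mono-ester, (1R,2R,5R,7R,8R,10S)-7-(tert-butyldimethylsilyloxy)-1-hydroxy-4,8,11,11-tetramethylbicyclo[5.4.0]undec-3-en-2-yl (2R,3R)-2,3-dimethyloxirane-2-carboxylate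
Conditions: DCC, DMAP (20 mol %), CH2Cl2, 0 °C → rt
Reagents that add atoms: none
Why: Steglich esterification with one equivalent of acid should acylate the allylic C2-OH ahead of the C1-OH, which is neopentyl next to C11.

Step 20
Reactants: 28 C2 mono-ester; 24 angelic acid
Product: 30 C7-silylated diester (C1 angelate and C2 epoxyangelate), via angelic trichlorobenzoic mixed anhydride 29 (not isolated)
Conditions: 24, 2,4,6-trichlorobenzoyl chloride, Et3N, toluene, rt; then 28, 80 °C
Reagents that add atoms: none
Why: Yamaguchi mixed-anhydride acylation run without a nucleophilic catalyst is the established way to angeloylate hindered alcohols without Z-to-E isomerisation to the tiglate.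

Step 21
Reactants: 30 silylated diester
Product: 31 C7 alcohol of the diester
Conditions: HF·pyridine, pyridine, THF, 0 °C → rt
Reagents that add atoms: none
Why: Buffered fluoride desilylation removes the secondary TBS ether, while both esters and the electron-poor glycidic epoxide should tolerate the medium.

Step 22
Reactants: 31 C7 alcohol
Product: 32 C7 ketone of the diester (C8-H, C8-Me)
Conditions: Dess–Martin periodinane, CH2Cl2, rt
Reagents that add atoms: none
Why: Dess–Martin oxidation of the only free hydroxyl is neutral and leaves the alkenes, esters and epoxide unchanged.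

Step 23
Reactants: 32 C7 ketone
Product: 33 C7=C8 trimethylsilyl enol ether of the diester
Conditions: TMSOTf, Et3N, CH2Cl2, 0 °C → rt
Reagents that add atoms: trimethylsilyl triflate (TMSOTf), C[Si](C)(C)OS(=O)(=O)C(F)(F)F
Why: Soft enolisation with TMSOTf and Et3N under equilibrating conditions favours the more substituted silyl enol ether C7=C8, and the ketone is the only carbonyl group with α-hydrogens.

Step 24
Reactants: 33 silyl enol ether
Product: 34 target CNP0332927.1
Conditions: Pd(OAc)2 (1.1 equiv), MeCN, rt
Reagents that add atoms: none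
Why: Saegusa–Ito oxidation, in which divalent palladium binds at C8 and syn β-hydride elimination of a C9 hydrogen gives the endocyclic C8=C9 enone under neutral conditions that leave C10, both esters and the epoxide as they are.

**Compound list**

1 | (S)-4-benzyl-3-propionyloxazolidin-2-one | CCC(=O)N1[C@@H](Cc2ccccc2)COC1=O | starting material
2 | 2-(benzyloxy)acetaldehyde | O=CCOCc1ccccc1 | starting material
3 | (S)-4-benzyl-3-[(2S,3S)-4-(benzyloxy)-3-hydroxy-2-methylbutanoyl]oxazolidin-2-one | C(OCc1ccccc1)[C@@H](O)[C@H](C)C(=O)N1[C@@H](Cc2ccccc2)COC1=O | intermediate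
4 | (S)-4-benzyl-3-[(2S,3S)-4-(benzyloxy)-3-(tert-butyldimethylsilyloxy)-2-methylbutanoyl]oxazolidin-2-one | C(OCc1ccccc1)[C@@H](O[Si](C)(C)C(C)(C)C)[C@H](C)C(=O)N1[C@@H](Cc2ccccc2)COC1=O | intermediate
5 | (2R,3S)-4-(benzyloxy)-3-(tert-butyldimethylsilyloxy)-2-methylbutan-1-ol | C(OCc1ccccc1)[C@@H](O[Si](C)(C)C(C)(C)C)[C@H](C)CO | intermediate
6 | [(2S,3S)-1-(benzyloxy)-4-iodo-3-methylbutan-2-yl]oxy(tert-butyl)dimethylsilane | C(OCc1ccccc1)[C@@H](O[Si](C)(C)C(C)(C)C)[C@H](C)CI | intermediate
7 | 2-methylprop-1-enylmagnesium bromide | CC(C)=C[Mg]Br | starting material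
8 | [(2S,3R)-1-(benzyloxy)-3,6-dimethylhept-5-en-2-yl]oxy(tert-butyl)dimethylsilane | C(OCc1ccccc1)[C@@H](O[Si](C)(C)C(C)(C)C)[C@H](C)CC=C(C)C | intermediate
9 | (2S,3R)-2-(tert-butyldimethylsilyloxy)-3,6-dimethylhept-5-en-1-ol | OC[C@@H](O[Si](C)(C)C(C)(C)C)[C@H](C)CC=C(C)C | intermediate
10 | (2S,3R)-2-(tert-butyldimethylsilyloxy)-3,6-dimethylhept-5-enal | O=C[C@@H](O[Si](C)(C)C(C)(C)C)[C@H](C)CC=C(C)C | intermediate
11 | cyclopentane-1,3-dione | O=C1CCC(=O)C1 | starting material
12 | 2-[(2S,3R)-2-(tert-butyldimethylsilyloxy)-3,6-dimethylhept-5-enylidene]cyclopentane-1,3-dione | O=C1CCC(=O)C1=C[C@@H](O[Si](C)(C)C(C)(C)C)[C@H](C)CC=C(C)C | intermediate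
13 | 2-[(2R,3R)-2-(tert-butyldimethylsilyloxy)-3,6-dimethylhept-5-enyl]-3-hydroxycyclopent-2-enone | OC1=C(C[C@@H](O[Si](C)(C)C(C)(C)C)[C@H](C)CC=C(C)C)C(=O)CC1 | intermediate
14 | benzyl 2-[(2R,3R)-2-(tert-butyldimethylsilyloxy)-3,6-dimethylhept-5-enyl]-3-oxocyclopent-1-enyl carbonate | O=C(OCc1ccccc1)OC1=C(C[C@@H](O[Si](C)(C)C(C)(C)C)[C@H](C)CC=C(C)C)C(=O)CC1 | intermediate
15 | tricyclic photoadduct: cyclopentanone (C1–C5), cyclobutane (C1, C5, C10, C11) and cyclohexane (C5–C10), all cis-fused, benzyl carbonate on C1 | O=C1CC[C@]2(OC(=O)OCc4ccccc4)C(C)(C)[C@H]3C[C@@H](C)[C@H](O[Si](C)(C)C(C)(C)C)C[C@@]123 | intermediate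
16 | the corresponding C1 cyclobutanol | O=C1CC[C@]2(O)C(C)(C)[C@H]3C[C@@H](C)[C@H](O[Si](C)(C)C(C)(C)C)C[C@@]123 | intermediate
17 | cis-fused (5R,7R,8R,10S)-7-(tert-butyldimethylsilyloxy)-8,11,11-trimethylbicyclo[5.4.0]undecane-1,4-dione | O=C1CCC(=O)[C@@H]2C[C@@H](O[Si](C)(C)C(C)(C)C)[C@H](C)C[C@@H]2C1(C)C | intermediate
18 | (4S,5R,7R,8R,10S)-7-(tert-butyldimethylsilyloxy)-4-hydroxy-4,8,11,11-tetramethylbicyclo[5.4.0]undecan-1-one | O=C1CC[C@](C)(O)[C@@H]2C[C@@H](O[Si](C)(C)C(C)(C)C)[C@H](C)C[C@@H]2C1(C)C | intermediate
19 | (2S,4S,5R,7R,8R,10S)-7-(tert-butyldimethylsilyloxy)-2,4-dihydroxy-4,8,11,11-tetramethylbicyclo[5.4.0]undecan-1-one (C2 configuration inconsequential) | O=C1[C@@H](O)C[C@](C)(O)[C@@H]2C[C@@H](O[Si](C)(C)C(C)(C)C)[C@H](C)C[C@@H]2C1(C)C | intermediate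
20 | (4S,5R,7R,8R,10S)-7-(tert-butyldimethylsilyloxy)-4-hydroxy-4,8,11,11-tetramethylbicyclo[5.4.0]undecane-1,2-dione | O=C1C(=O)C[C@](C)(O)[C@@H]2C[C@@H](O[Si](C)(C)C(C)(C)C)[C@H](C)C[C@@H]2C1(C)C | intermediate
21 | (5R,7R,8R,10S)-7-(tert-butyldimethylsilyloxy)-4,8,11,11-tetramethylbicyclo[5.4.0]undec-3-ene-1,2-dione | O=C1C(=O)C=C(C)[C@@H]2C[C@@H](O[Si](C)(C)C(C)(C)C)[C@H](C)C[C@@H]2C1(C)C | intermediate
22 | (2R,5R,7R,8R,10S)-7-(tert-butyldimethylsilyloxy)-2-hydroxy-4,8,11,11-tetramethylbicyclo[5.4.0]undec-3-en-1-one | O=C1[C@H](O)C=C(C)[C@@H]2C[C@@H](O[Si](C)(C)C(C)(C)C)[C@H](C)C[C@@H]2C1(C)C | intermediate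
23 | (1R,2R,5R,7R,8R,10S)-7-(tert-butyldimethylsilyloxy)-4,8,11,11-tetramethylbicyclo[5.4.0]undec-3-ene-1,2-diol | O[C@H]1[C@H](O)C=C(C)[C@@H]2C[C@@H](O[Si](C)(C)C(C)(C)C)[C@H](C)C[C@@H]2C1(C)C | intermediate
24 | angelic acid, (Z)-2-methylbut-2-enoic acid | C/C=C(/C)C(=O)O | starting material
25 | (Z)-2-methylbut-2-en-1-ol | C/C=C(/C)CO | intermediate
26 | [(2S,3R)-2,3-dimethyloxiran-2-yl]methanol | OC[C@]1(C)O[C@@H]1C | intermediate
27 | (2R,3R)-2,3-dimethyloxirane-2-carboxylic acid | OC(=O)[C@]1(C)O[C@@H]1C | intermediate
28 | C2 (2R,3R)-epoxyangelate of diol 23, C1-OH free | O[C@H]1[C@H](OC(=O)[C@]3(C)O[C@@H]3C)C=C(C)[C@@H]2C[C@@H](O[Si](C)(C)C(C)(C)C)[C@H](C)C[C@@H]2C1(C)C | intermediate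
29 | (Z)-2-methylbut-2-enoic 2,4,6-trichlorobenzoic anhydride | C/C=C(/C)C(=O)OC(=O)c1c(Cl)cc(Cl)cc1Cl | intermediate
30 | C1 angelate, C2 epoxyangelate, C7-OTBS | C/C=C(/C)C(=O)O[C@H]1[C@H](OC(=O)[C@]3(C)O[C@@H]3C)C=C(C)[C@@H]2C[C@@H](O[Si](C)(C)C(C)(C)C)[C@H](C)C[C@@H]2C1(C)C | intermediate
31 | C1 angelate, C2 epoxyangelate, (7R)-C7-OH | C/C=C(/C)C(=O)O[C@H]1[C@H](OC(=O)[C@]3(C)O[C@@H]3C)C=C(C)[C@@H]2C[C@@H](O)[C@H](C)C[C@@H]2C1(C)C | intermediate
32 | C1 angelate, C2 epoxyangelate, C7 ketone, (8R)-C8-Me | C/C=C(/C)C(=O)O[C@H]1[C@H](OC(=O)[C@]3(C)O[C@@H]3C)C=C(C)[C@@H]2CC(=O)[C@H](C)C[C@@H]2C1(C)C | intermediate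
33 | C1 angelate, C2 epoxyangelate, C7(OSiMe3)=C8(Me) silyl enol ether | C/C=C(/C)C(=O)O[C@H]1[C@H](OC(=O)[C@]3(C)O[C@@H]3C)C=C(C)[C@@H]2CC(O[Si](C)(C)C)=C(C)C[C@@H]2C1(C)C | intermediate
34 | CNP0332927.1, (1R,2R,5R,10S) diester with (2R,3R)-epoxyangelate at C2 and angelate at C1 | C/C=C(/C)C(=O)O[C@H]1[C@H](OC(=O)[C@]2(C)O[C@@H]2C)C=C(C)[C@@H]2CC(=O)C(C)=C[C@@H]2C1(C)C | target

Total step count: 24. Longest linear sequence: 21 (steps 1–15 and 19–24).

**Steps most likely to fail**

Step 10. Within the 1,4-biradical, hydrogen transfer from a C11 methyl group to C1, or reversion to 14, may outrun closure of the C1–C11 bond. That bond joins two fully substituted carbons next to quaternary C5.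

Step 14. Hydride may reach C2 from the β face, or attack C1 first, if ring B shields ring A less than assumed.

- The fallback sets out from 18 and brings oxygen rather than hydrogen to C2.
- Burgess dehydration is a syn elimination that cannot use H5, because H5 is anti to the β C4–O bond. It gives the β,γ-unsaturated ketone F1.
- KN(SiMe3)2 removes a C2 proton to give the extended dienolate, and the Davis oxaziridine hydroxylates its α-carbon C2.
- A substrate that admits reagents from the β face then gives the β alcohol directly, and the route is rejoined at 22.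

Step 20. Acylation of the neopentyl C1-OH may be so slow that Z-to-E isomerisation of the angeloyl unit or migration of the C2 acyl group takes over.

- The fallback sets out from 28 and builds the angelate on the alcohol.
- DCC/DMAP esterification with 2-[bis(2,2,2-trifluoroethoxy)phosphoryl]propanoic acid, which can react through a ketene-like species and cannot isomerise, gives the phosphonopropionate F2.
- Still–Gennari olefination of F2 with acetaldehyde (KN(SiMe3)2, 18-crown-6, THF, −78 °C) forms the Z-trisubstituted alkene and returns to the route at 30.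

**Further compounds**

F1 | step 14 | (5R,7R,8R,10S)-7-(tert-butyldimethylsilyloxy)-4,8,11,11-tetramethylbicyclo[5.4.0]undec-3-en-1-one | O=C1CC=C(C)[C@@H]2C[C@@H](O[Si](C)(C)C(C)(C)C)[C@H](C)C[C@@H]2C1(C)C
F2 | step 20 | C1 2-[bis(2,2,2-trifluoroethoxy)phosphoryl]propanoate of 28 (phosphonate α-carbon as a mixture) | CC(C(=O)O[C@H]1[C@H](OC(=O)[C@]3(C)O[C@@H]3C)C=C(C)[C@@H]2C[C@@H](O[Si](C)(C)C(C)(C)C)[C@H](C)C[C@@H]2C1(C)C)P(=O)(OCC(F)(F)F)OCC(F)(F)F
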